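**Retrosynthetic overview**

1. Locants are those of the azulene skeleton: five-membered ring C-1 (CHOH), C-2 (CH2), C-3 (C(OH)i-Pr), C-3a (CH), C-8a (C–CH3); seven-membered ring C-3a, C-4 (CH–O-ester), C-5, C-6 (=C–CH3), C-7, C-8, C-8a; β is the face of the 8a-methyl.
2. Target ⇒ (ester bond at C-4–O, two silyl ethers) diol 16 ⇒ (hydroxyl-directed reduction) C-4 ketone 15/14 ⇒ (dissolving-metal reduction of dienone and cyclopentanone) trans-fused 1,4-dione 13 ⇒ silyl dienol ether 12.
3. Key disconnection: 12 ⇒ α-diazo ketone 10 by an intramolecular Buchner reaction. Bond C-8a–C-3a closes the five-membered ring, and in the same operation the carbene carbon C-8a is inserted into the C-3a–C-8 bond of a benzene ring, which thereby becomes the seven-membered ring.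
4. 10 ⇒ aryl isopropyl ketone 4 (enantioselective Reformatsky addition, Weinreb ketone synthesis, diazo transfer) ⇒ m-cresol. Ring order: benzene ring (bought), then the five-membered ring, closed last; no ring is closed after the key step.
5. Enabling feature: the six ring atoms C-3a, C-4, C-5, C-6, C-7, C-8 carry the C-3 side chain, oxygen and CH3 in the 1,2,4-pattern of an O-silylated 2-acyl-5-methylphenol, and the seventh ring atom C-8a is quaternary, bears CH3 and sits next to oxygenated C-1, so it can be the carbene carbon of a 2-diazo-3-ketone.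

Key step: step 7

Remark: 4-(tert-butyldimethylsilyloxy)benzoic acid (19) is assumed not to be on the shelf and is made in step 12; the phenol oxygen of m-cresol is carried through the whole route and becomes the ester oxygen at C-4.

**Route**

Step 1
Reactants: 1 3-methylphenol (m-cresol)
Product: 3 1-(2-hydroxy-4-methylphenyl)-2-methylpropan-1-one, via 3-methylphenyl 2-methylpropanoate 2 (not isolated)
Conditions: i-PrCOCl (1.05 equiv), neat, 60 °C; then AlCl3 (1.3 equiv), 140 °C; aq. HCl
Reagents that add atoms: isobutyryl chloride, CC(C)C(Cl)=O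
Why: O-Acylation and then Fries rearrangement, which at high temperature should deliver the chelated ortho-hydroxy ketone at the unhindered position para to the methyl group.

Step 2
Reactants: 3 1-(2-hydroxy-4-methylphenyl)-2-methylpropan-1-one
Product: 4 1-[2-(tert-butyldimethylsilyloxy)-4-methylphenyl]-2-methylpropan-1-one
Conditions: t-BuMe2SiCl, imidazole, DMAP (cat.), DMF, 40 °C
Reagents that add atoms: tert-butyldimethylsilyl chloride, CC(C)(C)[Si](C)(C)Cl
Why: Standard silylation of the phenol, chosen so that this oxygen leaves the key step as a silyl enol ether that can be cleaved without acid.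

Step 3
Reactants: 4 1-[2-(tert-butyldimethylsilyloxy)-4-methylphenyl]-2-methylpropan-1-one
Product: 5 ethyl (3R)-3-[2-(tert-butyldimethylsilyloxy)-4-methylphenyl]-3-hydroxy-4-methylpentanoate
Conditions: ICH2CO2Et, Me2Zn, MnCl(salen) (20 mol%; salen = dianion of one enantiomer of N,N'-bis(3,5-di-tert-butylsalicylidene)cyclohexane-1,2-diamine, C36H52ClMnN2O2), 4-phenylpyridine N-oxide (25 mol%), t-BuOMe, 25 °C; aq. NH4Cl
Reagents that add atoms: ethyl iodoacetate, CCOC(=O)CI
Why: Catalytic enantioselective Reformatsky addition of the zinc enolate made from ICH2CO2Et and Me2Zn to an aryl alkyl ketone, in which the chiral MnCl(salen) complex differentiates the ketone faces; the ligand enantiomer that gives the (R)-carbinol is used.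

Step 4
Reactants: 5 ethyl (3R)-3-[2-(tert-butyldimethylsilyloxy)-4-methylphenyl]-3-hydroxy-4-methylpentanoate
Product: 6 ethyl (3R)-3-[2-(tert-butyldimethylsilyloxy)-4-methylphenyl]-4-methyl-3-(trimethylsilyloxy)pentanoate
Conditions: Me3SiOTf, 2,6-lutidine, CH2Cl2, −78 to 0 °C
Reagents that add atoms: trimethylsilyl trifluoromethanesulfonate, C[Si](C)(C)OS(=O)(=O)C(F)(F)F
Why: Silylation of the tertiary alcohol with the silyl triflate, which later prevents O–H insertion of the carbene and retro-aldol cleavage.

Step 5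
Reactants: 6 ethyl (3R)-3-[2-(tert-butyldimethylsilyloxy)-4-methylphenyl]-4-methyl-3-(trimethylsilyloxy)pentanoate
Product: 8 (5R)-5-[2-(tert-butyldimethylsilyloxy)-4-methylphenyl]-6-methyl-5-(trimethylsilyloxy)heptan-3-one, via Weinreb amide 7 (not isolated)
Conditions: MeNH(OMe)·HCl, i-PrMgCl, THF, −20 °C; then EtMgBr, −20 to 0 °C; aq. NH4Cl
Reagents that add atoms: ethylmagnesium bromide, CC[Mg]Br (N,O-dimethylhydroxylamine hydrochloride, CNOC.Cl, adds atoms only to 7)
Why: Weinreb ketone synthesis in one flask: the magnesium amide turns the ester into the N-methoxy-N-methylamide, whose chelated adduct with EtMgBr collapses to the ketone only on work-up.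

Step 6
Reactants: 8 (5R)-5-[2-(tert-butyldimethylsilyloxy)-4-methylphenyl]-6-methyl-5-(trimethylsilyloxy)heptan-3-one
Product: 10 (5R)-5-[2-(tert-butyldimethylsilyloxy)-4-methylphenyl]-2-diazo-6-methyl-5-(trimethylsilyloxy)heptan-3-one, via trifluoroacetyl diketone 9 (not isolated)
Conditions: LiN(SiMe3)2, THF, −78 °C; CF3CO2CH2CF3; aq. HCl work-up; then MsN3, Et3N, H2O, MeCN, 25 °C
Reagents that add atoms: methanesulfonyl azide, CS(=O)(=O)N=[N+]=[N-] (2,2,2-trifluoroethyl trifluoroacetate, FC(F)(F)COC(=O)C(F)(F)F, adds atoms only to 9)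
Why: Regitz-type deacylative diazo transfer: kinetic enolisation occurs at the unhindered CH2 of the ethyl group and not at the neopentyl-like CH2, the enolate is trifluoroacetylated, and MsN3 then replaces the trifluoroacetyl group by the diazo group.

Step 7
Reactants: 10 (5R)-5-[2-(tert-butyldimethylsilyloxy)-4-methylphenyl]-2-diazo-6-methyl-5-(trimethylsilyloxy)heptan-3-one
Product: 12 (3R,8aR)-4-(tert-butyldimethylsilyloxy)-6,8a-dimethyl-3-(propan-2-yl)-3-(trimethylsilyloxy)-3,8a-dihydroazulen-1(2H)-one, via norcaradiene 11 (not isolated)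
Conditions: Rh2(O2CCF3)4 (1 mol%), CH2Cl2, 25 °C, slow addition of 10
Reagents that add atoms: none
Why: Rh2(O2CCF3)4 expels N2 from 10 to give an electrophilic rhodium carbene at the methyl-bearing carbon, which adds across the ipso–ortho bond of the electron-rich arene to give norcaradiene 11; disrotatory 6π-electrocyclic opening of its cyclopropane bond then expands the benzene ring by one carbon to the cycloheptatriene 12 (intramolecular Buchner reaction, the known route from 1-diazo-4-arylbutan-2-ones, including alkyl-substituted ones, to 3,8a-dihydroazulen-1(2H)-ones). The cyclopentanone ring (C-1, C-2, C-3, C-3a, C-8a) is closed by the carbene-to-ipso bond C-8a–C-3a through a three-atom tether in the cyclopropanation mode (a 5-exo closure onto the arene), and the seven-membered ring is not closed but grows out of the six-membered ring that was there from the start. The one new stereocenter that remains, quaternary C-8a, is controlled by the silyloxy carbinol C-3: the tether has to leave the arene plane on the face that is attacked, the small OSiMe3 group then lies near the plane beside the ortho silyloxy substituent and the isopropyl group points to the opposite face (least A1,3 strain), which puts 8a-CH3 cis to the C-3 oxygen, in line with the high diastereoselection known for substrates with a benzylic substituent. Regioselectivity (addition to the unsubstituted ortho carbon C-8, not to the silyloxy-bearing C-4) is secured by the bulk of the aryl silyl ether and of the fully substituted benzylic carbon. Chemoselectivity over C–H insertion into the isopropyl group and over 1,2-hydride shift of the methyl carbene is secured by the perfluorocarboxylate ligands, which are known to steer such carbenes to aromatic cycloaddition, and by the silyl cap on the tertiary alcohol, which excludes O–H insertion.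

Step 8
Reactants: 12 (3R,8aR)-4-(tert-butyldimethylsilyloxy)-6,8a-dimethyl-3-(propan-2-yl)-3-(trimethylsilyloxy)-3,8a-dihydroazulen-1(2H)-one
Product: 13 3β-hydroxy-6,8a-dimethyl-3α-(propan-2-yl)-2,3,3a,8a-tetrahydroazulene-1,4-dione (trans-fused: 3a-H α; 8a-CH3 β)
Conditions: Bu4NF (2.5 equiv), AcOH (5 equiv), THF, 0 °C
Reagents that add atoms: none
Why: Fluoride cleaves the trimethylsilyl ether and the silyl enol ether, and the cross-conjugated enolate can be protonated only at C-3a, which should happen on the convex face of the cycloheptatriene, anti to the 8a-methyl and the C-3 oxygen, to give the trans ring fusion that is also expected to be the more stable one (C-4 cis to OH and not to isopropyl); the buffered medium avoids acid ionisation of the allylic tertiary C-3–O bond.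

Step 9
Reactants: 13 3β-hydroxy-6,8a-dimethyl-3α-(propan-2-yl)-2,3,3a,8a-tetrahydroazulene-1,4-dione
Product: 14 1β,3β-dihydroxy-6,8a-dimethyl-3α-(propan-2-yl)-1,2,3,3a,8,8a-hexahydroazulen-4(5H)-one (trans-fused)
Conditions: Li (8 equiv), NH3(l)/THF, t-BuOH (2.5 equiv), −78 °C; then solid NH4Cl
Reagents that add atoms: none
Why: Dissolving-metal (Birch-type) reduction: the linear dienone takes up two electrons and a proton at C-8 to give a dienolate that is protonated kinetically at C-5 on quenching, which leaves the C-6=C-7 double bond out of conjugation, and the cyclopentanone is reduced to the more stable 1β-alcohol, cis to the angular methyl as in the reduction of 17-oxo steroids.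

Step 10
Reactants: 14 1β,3β-dihydroxy-6,8a-dimethyl-3α-(propan-2-yl)-1,2,3,3a,8,8a-hexahydroazulen-4(5H)-one
Product: 15 1β-(tert-butyldimethylsilyloxy)-3β-hydroxy-6,8a-dimethyl-3α-(propan-2-yl)-1,2,3,3a,8,8a-hexahydroazulen-4(5H)-one (trans-fused)
Conditions: t-BuMe2SiOTf (1.1 equiv), 2,6-lutidine, CH2Cl2, −78 °C
Reagents that add atoms: tert-butyldimethylsilyl trifluoromethanesulfonate, CC(C)(C)[Si](C)(C)OS(=O)(=O)C(F)(F)F
Why: Silylation of the secondary alcohol in the presence of the hindered tertiary one, so that later only the C-4 hydroxyl is free for acylation.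

Step 11
Reactants: 15 1β-(tert-butyldimethylsilyloxy)-3β-hydroxy-6,8a-dimethyl-3α-(propan-2-yl)-1,2,3,3a,8,8a-hexahydroazulen-4(5H)-one
Product: 16 1β-(tert-butyldimethylsilyloxy)-6,8a-dimethyl-3α-(propan-2-yl)-1,2,3,3a,4,5,8,8a-octahydroazulene-3β,4α-diol (trans-fused)
Conditions: Me4NBH(OAc)3, AcOH/MeCN (1:1), −25 °C
Reagents that add atoms: none
Why: Evans–Saksena reduction: the C-3 hydroxyl binds the triacetoxyborohydride and delivers hydride to the β-face of the C-4 ketone through a six-membered transition state, which gives the 4α-alcohol (anti-1,3-diol) under acidic conditions that do not move the β,γ-double bond into conjugation.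

Step 12
Reactants: 17 4-hydroxybenzoic acid
Product: 19 4-(tert-butyldimethylsilyloxy)benzoic acid, via bis-silyl ester 18 (not isolated)
Conditions: t-BuMe2SiCl (2.3 equiv), imidazole, DMF, 25 °C; then AcOH/THF/H2O, 25 °C
Reagents that add atoms: tert-butyldimethylsilyl chloride, CC(C)(C)[Si](C)(C)Cl
Why: Silylation of both acidic hydroxyls and selective hydrolysis of the much more labile silyl ester.

Step 13
Reactants: 16 1β-(tert-butyldimethylsilyloxy)-6,8a-dimethyl-3α-(propan-2-yl)-1,2,3,3a,4,5,8,8a-octahydroazulene-3β,4α-diol; 19 4-(tert-butyldimethylsilyloxy)benzoic acid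
Product: 20 1β-(tert-butyldimethylsilyloxy)-3β-hydroxy-6,8a-dimethyl-3α-(propan-2-yl)-1,2,3,3a,4,5,8,8a-octahydroazulen-4α-yl 4-(tert-butyldimethylsilyloxy)benzoate
Conditions: EDC·HCl, DMAP, CH2Cl2, 25 °C
Reagents that add atoms: none
Why: Steglich esterification of the only free secondary alcohol, the tertiary C-3 hydroxyl being too hindered to react.

Step 14
Reactants: 20 1β-(tert-butyldimethylsilyloxy)-3β-hydroxy-6,8a-dimethyl-3α-(propan-2-yl)-1,2,3,3a,4,5,8,8a-octahydroazulen-4α-yl 4-(tert-butyldimethylsilyloxy)benzoate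
Product: 21 (1R,3R,3aS,4S,8aR)-1,3-dihydroxy-6,8a-dimethyl-3-(propan-2-yl)-1,2,3,3a,4,5,8,8a-octahydroazulen-4-yl 4-hydroxybenzoate
Conditions: HF·pyridine, pyridine/THF, 0 to 25 °C
Reagents that add atoms: none
Why: Fluoride cleaves the alkyl and the aryl silyl ether under buffered conditions that leave the benzoate, the tertiary alcohol and the trisubstituted alkene untouched.

**Compound list**

1 | 3-methylphenol (m-cresol) | Cc1cccc(O)c1 | starting material
2 | 3-methylphenyl 2-methylpropanoate | CC(C)C(=O)Oc1cccc(C)c1 | intermediate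
3 | 1-(2-hydroxy-4-methylphenyl)-2-methylpropan-1-one | CC(C)C(=O)c1ccc(C)cc1O | intermediate
4 | 1-[2-(tert-butyldimethylsilyloxy)-4-methylphenyl]-2-methylpropan-1-one | CC(C)C(=O)c1ccc(C)cc1O[Si](C)(C)C(C)(C)C | intermediate
5 | ethyl (3R)-3-[2-(tert-butyldimethylsilyloxy)-4-methylphenyl]-3-hydroxy-4-methylpentanoate | CCOC(=O)C[C@@](O)(C(C)C)c1ccc(C)cc1O[Si](C)(C)C(C)(C)C | intermediate
6 | ethyl (3R)-3-[2-(tert-butyldimethylsilyloxy)-4-methylphenyl]-4-methyl-3-(trimethylsilyloxy)pentanoate | CCOC(=O)C[C@@](O[Si](C)(C)C)(C(C)C)c1ccc(C)cc1O[Si](C)(C)C(C)(C)C | intermediate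
7 | (3R)-3-[2-(tert-butyldimethylsilyloxy)-4-methylphenyl]-N-methoxy-N,4-dimethyl-3-(trimethylsilyloxy)pentanamide (Weinreb amide) | CON(C)C(=O)C[C@@](O[Si](C)(C)C)(C(C)C)c1ccc(C)cc1O[Si](C)(C)C(C)(C)C | intermediate
8 | (5R)-5-[2-(tert-butyldimethylsilyloxy)-4-methylphenyl]-6-methyl-5-(trimethylsilyloxy)heptan-3-one | CCC(=O)C[C@@](O[Si](C)(C)C)(C(C)C)c1ccc(C)cc1O[Si](C)(C)C(C)(C)C | intermediate
9 | (6R)-6-[2-(tert-butyldimethylsilyloxy)-4-methylphenyl]-1,1,1-trifluoro-3,7-dimethyl-6-(trimethylsilyloxy)octane-2,4-dione (C-3 epimers, enolised) | CC(C(=O)C(F)(F)F)C(=O)C[C@@](O[Si](C)(C)C)(C(C)C)c1ccc(C)cc1O[Si](C)(C)C(C)(C)C | intermediate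
10 | (5R)-5-[2-(tert-butyldimethylsilyloxy)-4-methylphenyl]-2-diazo-6-methyl-5-(trimethylsilyloxy)heptan-3-one | CC(=[N+]=[N-])C(=O)C[C@@](O[Si](C)(C)C)(C(C)C)c1ccc(C)cc1O[Si](C)(C)C(C)(C)C | intermediate
11 | norcaradiene valence tautomer of 12 (cyclopropane C-3a/C-8/C-8a; 8a-CH3 and 3-OSiMe3 cis) | C[C@]12C(=O)C[C@@](O[Si](C)(C)C)(C(C)C)[C@@]1(C(O[Si](C)(C)C(C)(C)C)=CC(C)=C3)[C@@H]23 | intermediate
12 | (3R,8aR)-4-(tert-butyldimethylsilyloxy)-6,8a-dimethyl-3-(propan-2-yl)-3-(trimethylsilyloxy)-3,8a-dihydroazulen-1(2H)-one (8a-CH3 and 3-OSiMe3 cis) | CC1=CC(O[Si](C)(C)C(C)(C)C)=C2[C@](O[Si](C)(C)C)(C(C)C)CC(=O)[C@]2(C)C=C1 | intermediate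
13 | 3β-hydroxy-6,8a-dimethyl-3α-(propan-2-yl)-2,3,3a,8a-tetrahydroazulene-1,4-dione (trans-fused: 3a-H α; 8a-CH3 β) | CC1=CC(=O)[C@H]2[C@](O)(C(C)C)CC(=O)[C@]2(C)C=C1 | intermediate
14 | 1β,3β-dihydroxy-6,8a-dimethyl-3α-(propan-2-yl)-1,2,3,3a,8,8a-hexahydroazulen-4(5H)-one (trans-fused) | CC1=CC[C@@]2(C)[C@H](O)C[C@@](O)(C(C)C)[C@@H]2C(=O)C1 | intermediate
15 | 1β-(tert-butyldimethylsilyloxy)-3β-hydroxy-6,8a-dimethyl-3α-(propan-2-yl)-1,2,3,3a,8,8a-hexahydroazulen-4(5H)-one (trans-fused) | CC1=CC[C@@]2(C)[C@H](O[Si](C)(C)C(C)(C)C)C[C@@](O)(C(C)C)[C@@H]2C(=O)C1 | intermediate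
16 | 1β-(tert-butyldimethylsilyloxy)-6,8a-dimethyl-3α-(propan-2-yl)-1,2,3,3a,4,5,8,8a-octahydroazulene-3β,4α-diol (trans-fused) | CC1=CC[C@@]2(C)[C@H](O[Si](C)(C)C(C)(C)C)C[C@@](O)(C(C)C)[C@@H]2[C@@H](O)C1 | intermediate
17 | 4-hydroxybenzoic acid | OC(=O)c1ccc(O)cc1 | starting material
18 | tert-butyldimethylsilyl 4-(tert-butyldimethylsilyloxy)benzoate | CC(C)(C)[Si](C)(C)OC(=O)c1ccc(O[Si](C)(C)C(C)(C)C)cc1 | intermediate
19 | 4-(tert-butyldimethylsilyloxy)benzoic acid | CC(C)(C)[Si](C)(C)Oc1ccc(C(=O)O)cc1 | intermediate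
20 | 1β-(tert-butyldimethylsilyloxy)-3β-hydroxy-6,8a-dimethyl-3α-(propan-2-yl)-1,2,3,3a,4,5,8,8a-octahydroazulen-4α-yl 4-(tert-butyldimethylsilyloxy)benzoate | CC1=CC[C@@]2(C)[C@H](O[Si](C)(C)C(C)(C)C)C[C@@](O)(C(C)C)[C@@H]2[C@@H](OC(=O)c2ccc(O[Si](C)(C)C(C)(C)C)cc2)C1 | intermediate
21 | (1R,3R,3aS,4S,8aR)-1,3-dihydroxy-6,8a-dimethyl-3-(propan-2-yl)-1,2,3,3a,4,5,8,8a-octahydroazulen-4-yl 4-hydroxybenzoate | CC1=CC[C@@]2(C)[C@H](O)C[C@@](O)(C(C)C)[C@@H]2[C@@H](OC(=O)c2ccc(O)cc2)C1 | target

**Step count**

Total step count: 14. Longest linear sequence: 13 (steps 1 to 11, 13 and 14; step 12 is a side branch).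

**Steps most likely to fail**

1. Step 7. What may go wrong: the methyl-substituted carbene may undergo 1,2-hydride migration to an enone or insert into the isopropyl C–H bond faster than it adds to the arene, or the two faces of the arene may not be told apart well enough. Fallback: from 6, the same one-flask Weinreb sequence with MeMgBr in place of EtMgBr would give the methyl ketone F1. Detrifluoroacetylative diazo transfer as in step 6 would give the terminal diazo ketone F2, whose carbene has no β-hydrogen and is the classical substrate type of this reaction. Rh2(O2CCF3)4 would then give the 8a-unsubstituted azulenone F3, whose C-8a configuration does not matter. Deprotonation with KN(SiMe3)2 and C-methylation with MeI at C-8a, on the face anti to the isopropyl group, would return to 12.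

2. Step 9. What may go wrong: over-reduction of the C-4 carbonyl, movement of the double bond into conjugation during protonation of the dienolate, or poor facial control in the ketyl reduction at C-1. Fallback: from 13, NaBH4 in CH2Cl2/MeOH at −78 °C would reduce only the saturated cyclopentanone, with hydride from the α-face, to the hydroxy dienone F4. Silylation with t-BuMe2SiOTf and 2,6-lutidine would give the silyl ether F5. Li in NH3 would then have only the dienone to reduce and would lead directly to 15.

3. Step 3. What may go wrong: slow addition to the hindered, ortho-substituted isopropyl ketone and insufficient enantiofacial discrimination by the catalyst. Fallback: from 4, a classical zinc Reformatsky reaction with ethyl bromoacetate would give the racemic hydroxy ester F6, and separation of its enantiomers by preparative chromatography on a chiral stationary phase would return to 5.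

**Further compounds**

F1 | step 7 | (4R)-4-[2-(tert-butyldimethylsilyloxy)-4-methylphenyl]-5-methyl-4-(trimethylsilyloxy)hexan-2-one | CC(=O)C[C@@](O[Si](C)(C)C)(C(C)C)c1ccc(C)cc1O[Si](C)(C)C(C)(C)C
F2 | step 7 | (4R)-4-[2-(tert-butyldimethylsilyloxy)-4-methylphenyl]-1-diazo-5-methyl-4-(trimethylsilyloxy)hexan-2-one | [N-]=[N+]=CC(=O)C[C@@](O[Si](C)(C)C)(C(C)C)c1ccc(C)cc1O[Si](C)(C)C(C)(C)C
F3 | step 7 | (3R)-4-(tert-butyldimethylsilyloxy)-6-methyl-3-(propan-2-yl)-3-(trimethylsilyloxy)-3,8a-dihydroazulen-1(2H)-one (either C-8a epimer) | CC1=CC(O[Si](C)(C)C(C)(C)C)=C2[C@](O[Si](C)(C)C)(C(C)C)CC(=O)C2C=C1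
F4 | step 9 | 1β,3β-dihydroxy-6,8a-dimethyl-3α-(propan-2-yl)-1,2,3,3a-tetrahydroazulen-4(8aH)-one (trans-fused) | CC1=CC(=O)[C@H]2[C@](O)(C(C)C)C[C@@H](O)[C@]2(C)C=C1
F5 | step 9 | 1β-(tert-butyldimethylsilyloxy)-3β-hydroxy-6,8a-dimethyl-3α-(propan-2-yl)-1,2,3,3a-tetrahydroazulen-4(8aH)-one (trans-fused) | CC1=CC(=O)[C@H]2[C@](O)(C(C)C)C[C@@H](O[Si](C)(C)C(C)(C)C)[C@]2(C)C=C1
F6 | step 3 | racemic ethyl 3-[2-(tert-butyldimethylsilyloxy)-4-methylphenyl]-3-hydroxy-4-methylpentanoate | CCOC(=O)CC(O)(C(C)C)c1ccc(C)cc1O[Si](C)(C)C(C)(C)C
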